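The constants of this flask have to come from the alder run, so the charges and readings stand first.

- alder: starting complex 0.050 M (fed, over 25 s); incoming ligand 0.105 M; run made earlier
- flask: starting complex 0.10 M (fed, over 25 s); incoming ligand 0.105 M; time 10 min

alder run (percent of the starting complex charged)

| time / s | complex with two exchanged / % | complex with one exchanged / % |
|---|---|---|
| 10.0 | 1.5 | 3.0 |
| 20.0 | 7.2 | 7.0 |
| 30.0 | 17.3 | 12.0 |
| 60.0 | 43.8 | 10.3 |
| 120 | 66.7 | 6.9 |

(each reading ± 0.5 percentage points)

- the reaction counts as stopped when no species that holds the starting complex changes by six tenths of a point or more over the second half of the time
- percentages count the whole charge, also what has not yet gone in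

* why nothing more happens at 10 min, or that something still does (all of the starting complex has reacted / forward and back rates have come level / the incoming ligand has run out first / it is still moving)
* how much complex with two exchanged there is at 10 min, in percent of the starting complex charged
* how much complex with one exchanged there is at 10 min, in percent of the starting complex charged

At 120 s the alder run holds 66.7% of complex with two exchanged, far more than the 6.9% with one exchanged. So I take the second exchange as keeping pace with the first, and I read what each reacted complex costs in incoming ligand:

n = (c(one exchanged) + 2 c(two exchanged)) / (c(one exchanged) + c(two exchanged)) = 1.91

The ligand balance of the alder run leaves 0.0560 M at 60.0 s and 0.0348 M at 120 s. The loss of starting complex between those readings then gives a constant for the first exchange, as a reading: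

k = 0.203 /M/s

For this flask I define one more quantity:

reach = c(incoming ligand) / (n c(starting complex)) = 55.1%

This is the ligand's reach, the share x of the charge reacted at which the ligand factor below comes to zero. It lies below the whole charge, which makes the incoming ligand the limiting reagent in my reckoning.

rate, as share of the charge per second = 0.0213 /s × (1 − x) × (1 − x/reach)

At x = 27.6% the complex factor is 0.724 and the ligand factor 0.5. At the reach the complex factor still stands at 0.449, but the ligand factor is zero. The last gap closes with a time of 57.6 s, much shorter than 10 min, so I commit to 55.1% reacted.

The forecast says that the incoming ligand has run out first, and it gives 47.6% of complex with two exchanged and 9.8% with one exchanged; in its words, “Ligand therefore runs out”. Its two products add up to 57.4%, more than my 55.1%.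

In the flask at 10 min, forward and back rates have come level, with 43.8% of complex with two exchanged and 8.69% with one exchanged.

    starting complex + incoming ligand ⇌ leaving ligand + complex with one exchanged (K = 2.03, k = 0.235 /M/s)
    complex with one exchanged + incoming ligand ⇌ leaving ligand + complex with two exchanged (K = 56.0, k = 1.17 /M/s)

The two products hold 52.5%, less than the reach of 55.1%. The incoming ligand stands at 8.30% of its charge at 5.00 min and at 8.26% at 100 min, beside 0.0963 M of leaving ligand. The neighbouring flask is the same flask with 0.025 M of starting complex instead. Its reach is 220%, above the whole charge, so by this reckoning the complex factor comes to zero and 54.5% of the incoming ligand stays. That flask holds 0.707% of starting complex and 53% of its incoming ligand at 10.0 min.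

Readings and results were computed with constants of no real substance; scatter was added.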